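## Retrosynthetic overview

1. Target 24 ⇐ des-ethyl keto acid 22 by substrate-controlled ethylation at C3, anti to the quaternary C4.
2. 22 ⇐ acyclic diol 17 in one anodic oxidation / intramolecular Diels–Alder (IMDA) / oxidation relay. The C3a–C7a and C4–C5 bonds form in the same [4+2] event, so the cyclopentane and cyclohexene rings close together and four stereocentres are set.
3. 17 ⇐ trienal 11 + silyl dienolate 15 by vinylogous Mukaiyama aldol, then ester reduction.
4. 11 ⇐ (R)-Roche ester 1 by two formyl-ylide Wittig homologations and a benzyl Horner–Wadsworth–Emmons (HWE) olefination. Its stereocentre (C1) is the only one purchased and directs all the others.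

Assumption: positions are cited in the indene numbering of the target (C1 methyl-bearing, C2 ketone, C3, C3a, C4 acid-bearing, C5 styryl-bearing, C6=C7, C7a).
Assumption: 1, 2, 5, 8, 12, 13 and 23 are catalogue chemicals, and every phenyltriene intermediate (9 onward) is handled with exclusion of light.
Assumption: step 10 gives mainly the Felkin carbinol shown; its C2 epimer is carried along because that centre becomes the ketone in step 12.

## Route

Step 1
Reactants: 1 methyl (R)-3-hydroxy-2-methylpropanoate ((R)-Roche ester); 2 tert-butyldimethylsilyl chloride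
Product: 3 methyl (R)-3-[(tert-butyldimethylsilyl)oxy]-2-methylpropanoate
Conditions: TBSCl, imidazole, DMF, 0 °C to rt
Reagents that add atoms: tert-butyldimethylsilyl chloride, CC(C)(C)[Si](C)(C)Cl
Why: Imidazole-mediated O-silylation (silyl ether protection) masks the carbon that later becomes C2 and leaves the stereocentre untouched.

Step 2
Reactants: 3 methyl (R)-3-[(tert-butyldimethylsilyl)oxy]-2-methylpropanoate
Product: 4 (R)-3-[(tert-butyldimethylsilyl)oxy]-2-methylpropanal
Conditions: i-Bu2AlH (1.05 equiv), CH2Cl2, −78 °C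
Reagents that add atoms: none
Why: Low-temperature i-Bu2AlH half-reduction stops at the aluminium hemiacetal, which releases the α-chiral aldehyde on work-up without epimerisation.

Step 3
Reactants: 4 (R)-3-[(tert-butyldimethylsilyl)oxy]-2-methylpropanal; 5 2-(triphenylphosphoranylidene)butanal
Product: 6 (2E,4S)-5-[(tert-butyldimethylsilyl)oxy]-2-ethyl-4-methylpent-2-enal
Conditions: 5, toluene, 85 °C
Reagents that add atoms: 2-(triphenylphosphoranylidene)butanal, CCC(C=O)=P(c1ccccc1)(c1ccccc1)c1ccccc1
Why: Wittig olefination with the non-basic formyl-stabilised ylide gives the (E)-trisubstituted enal (future C7a=C7 with its ethyl group) without touching the allylic stereocentre.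

Step 4
Reactants: 6 (2E,4S)-5-[(tert-butyldimethylsilyl)oxy]-2-ethyl-4-methylpent-2-enal; 5 2-(triphenylphosphoranylidene)butanal
Product: 7 (2E,4E,6S)-7-[(tert-butyldimethylsilyl)oxy]-2,4-diethyl-6-methylhepta-2,4-dienal
Conditions: 5, toluene, 110 °C
Reagents that add atoms: 2-(triphenylphosphoranylidene)butanal, CCC(C=O)=P(c1ccccc1)(c1ccccc1)c1ccccc1
Why: A second stabilised-ylide Wittig olefination adds the C6=C5 unit with (E) geometry, which places the later styryl group "outside" on the diene terminus.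

Step 5
Reactants: 7 (2E,4E,6S)-7-[(tert-butyldimethylsilyl)oxy]-2,4-diethyl-6-methylhepta-2,4-dienal; 8 diethyl benzylphosphonate
Product: 9 tert-butyl{[(2S,3E,5E,7E)-4,6-diethyl-2-methyl-8-phenylocta-3,5,7-trien-1-yl]oxy}dimethylsilane
Conditions: 8, NaH, THF, 0 °C; then 7, −78 to 0 °C, dark
Reagents that add atoms: diethyl benzylphosphonate, CCOP(=O)(Cc1ccccc1)OCC
Why: HWE olefination with the preformed benzylphosphonate anion gives the (E)-styryl bond, and adding the aldehyde cold makes carbonyl addition outrun vinylogous deprotonation at the stereocentre.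

Step 6
Reactants: 9 tert-butyl{[(2S,3E,5E,7E)-4,6-diethyl-2-methyl-8-phenylocta-3,5,7-trien-1-yl]oxy}dimethylsilane
Product: 10 (2S,3E,5E,7E)-4,6-diethyl-2-methyl-8-phenylocta-3,5,7-trien-1-ol
Conditions: Bu4NF, THF, 0 °C to rt, dark
Reagents that add atoms: none
Why: Fluoride-induced desilylation frees the primary alcohol under conditions that leave the triene and the stereocentre alone.

Step 7
Reactants: 10 (2S,3E,5E,7E)-4,6-diethyl-2-methyl-8-phenylocta-3,5,7-trien-1-ol
Product: 11 (2S,3E,5E,7E)-4,6-diethyl-2-methyl-8-phenylocta-3,5,7-trienal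
Conditions: Dess–Martin periodinane, NaHCO3, CH2Cl2, 0 °C, dark; used crude at once
Reagents that add atoms: none
Why: Buffered Dess–Martin oxidation is base-free and fast, so the β,γ-unsaturated α-methyl aldehyde is obtained without epimerisation or migration of the double bond into conjugation.

Step 8
Reactants: 12 (E)-2-ethylbut-2-enoic acid; 13 methanol
Product: 14 methyl (E)-2-ethylbut-2-enoate
Conditions: MeOH, H2SO4 (cat.), reflux
Reagents that add atoms: methanol, CO
Why: Fischer esterification gives the methyl ester needed for dienolate formation.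

Step 9
Reactants: 14 methyl (E)-2-ethylbut-2-enoate; 2 tert-butyldimethylsilyl chloride
Product: 15 tert-butyl[(2-ethyl-1-methoxybuta-1,3-dien-1-yl)oxy]dimethylsilane (ketene acetal E/Z mixture)
Conditions: LiN(i-Pr)2, THF/DMPU, −78 °C; then TBSCl
Reagents that add atoms: tert-butyldimethylsilyl chloride, CC(C)(C)[Si](C)(C)Cl
Why: Kinetic γ-deprotonation of the enoate and O-silylation of the lithium dienolate give the vinylogous silyl ketene acetal.

Step 10
Reactants: 11 (2S,3E,5E,7E)-4,6-diethyl-2-methyl-8-phenylocta-3,5,7-trienal; 15 tert-butyl[(2-ethyl-1-methoxybuta-1,3-dien-1-yl)oxy]dimethylsilane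
Product: 16 methyl (2E,5S,6S,7E,9E,11E)-2,8,10-triethyl-5-hydroxy-6-methyl-12-phenyldodeca-2,7,9,11-tetraenoate
Conditions: 15 (1.5 equiv), BF3·OEt2 (1.1 equiv), CH2Cl2/Et2O, −78 °C, dark
Reagents that add atoms: tert-butyl[(2-ethyl-1-methoxybuta-1,3-dien-1-yl)oxy]dimethylsilane, C=CC(CC)=C(OC)O[Si](C)(C)C(C)(C)C
Why: Vinylogous Mukaiyama aldol reaction, in which the γ-carbon of the silyl dienolate attacks the BF3-activated aldehyde to form the C2–C3 bond and the (E)-enoate; the new carbinol forms mainly in the Felkin–Anh sense but is only a placeholder for the ketone.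

Step 11
Reactants: 16 methyl (2E,5S,6S,7E,9E,11E)-2,8,10-triethyl-5-hydroxy-6-methyl-12-phenyldodeca-2,7,9,11-tetraenoate
Product: 17 (2E,5S,6S,7E,9E,11E)-2,8,10-triethyl-6-methyl-12-phenyldodeca-2,7,9,11-tetraene-1,5-diol
Conditions: i-Bu2AlH (3.5 equiv), CH2Cl2, −78 to 0 °C, dark
Reagents that add atoms: none
Why: i-Bu2AlH 1,2-reduction takes the enoate to the primary allylic alcohol without touching the alkenes or the stereocentres.

Step 12
Reactants: 17 (2E,5S,6S,7E,9E,11E)-2,8,10-triethyl-6-methyl-12-phenyldodeca-2,7,9,11-tetraene-1,5-diol; 18 water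
Product: 22 (1S,3aS,4R,5S,7aR)-4,5,7-triethyl-1-methyl-2-oxo-5-[(E)-2-phenylethenyl]-2,3,3a,4,5,7a-hexahydro-1H-indene-4-carboxylic acid, via hydroxy enal 19 (not isolated), via bicyclic hydroxy aldehyde 20 (not isolated), via bicyclic keto aldehyde 21 (not isolated)
Conditions: 4-acetamido-TEMPO (ACT, 10 mol%), NaHCO3/Na2CO3 buffer (pH 10)–MeCN 1:1, carbon-foam anode/Pt cathode, undivided cell, 0.7 V vs Ag/AgCl, dark: 5 °C, 2.1 F/mol; current off, 60 °C until 19 is consumed; then 25 °C to 6.5 F/mol total; aq. HCl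
Reagents that add atoms: water, O
Why: Proposed new method: an aminoxyl-electrocatalytic oxidation/IMDA/oxidation relay under one anode programme, in which the anodically regenerated oxoammonium of ACT (about 0.6 V vs Ag/AgCl, well below the >1.1 V needed to ionise the phenyltriene) dehydrogenates the unhindered primary allylic alcohol to enal 19 much faster than the flanked secondary carbinol; 19 then closes in the aqueous electrolyte by an endo (formyl under the diene) intramolecular [4+2] cycloaddition through the conformer whose C1–H eclipses the diene (A(1,3) strain against the C7 ethyl), so the Roche stereocentre fixes the diene face and with it C7a, C3a, C4 and C5 (trans ring fusion, diene and dienophile geometry transferred suprafacially), and the same mediator finally oxidises the now-saturated carbinol to the ketone and the non-enolisable aldehyde, via its hydrate, to the acid; the closest known reaction types are ACT-mediated anodic oxidation of alcohols and aldehydes and chemical-oxidant-triggered (MnO2 or Dess–Martin) oxidation/IMDA cascades.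

Step 13
Reactants: 22 (1S,3aS,4R,5S,7aR)-4,5,7-triethyl-1-methyl-2-oxo-5-[(E)-2-phenylethenyl]-2,3,3a,4,5,7a-hexahydro-1H-indene-4-carboxylic acid; 23 iodoethane
Product: 24 (1S,3S,3aR,4R,5S,7aR)-3,4,5,7-tetraethyl-1-methyl-2-oxo-5-[(E)-2-phenylethenyl]-2,3,3a,4,5,7a-hexahydro-1H-indene-4-carboxylic acid (target CNP0420507.2)
Conditions: LiN(i-Pr)2 (2.3 equiv), THF, −78 °C; EtI, DMPU, −78 to −20 °C; aq. HCl
Reagents that add atoms: iodoethane, CCI
Why: Kinetic enolate alkylation, in which LiN(i-Pr)2 forms the carboxylate plus the less substituted (C3) enolate and ethyl iodide enters anti to the adjacent C3a–C4 bond, giving the 3-ethyl group trans to the quaternary C4 (also the thermodynamic arrangement) while C1 is not deprotonated.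

## Compound list

1 | methyl (R)-3-hydroxy-2-methylpropanoate ((R)-Roche ester) | COC(=O)[C@H](C)CO | starting material
2 | tert-butyldimethylsilyl chloride | CC(C)(C)[Si](C)(C)Cl | starting material
3 | methyl (R)-3-[(tert-butyldimethylsilyl)oxy]-2-methylpropanoate | COC(=O)[C@H](C)CO[Si](C)(C)C(C)(C)C | intermediate
4 | (R)-3-[(tert-butyldimethylsilyl)oxy]-2-methylpropanal | O=C[C@H](C)CO[Si](C)(C)C(C)(C)C | intermediate
5 | 2-(triphenylphosphoranylidene)butanal | CCC(C=O)=P(c1ccccc1)(c1ccccc1)c1ccccc1 | starting material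
6 | (2E,4S)-5-[(tert-butyldimethylsilyl)oxy]-2-ethyl-4-methylpent-2-enal | O=C/C(CC)=C/[C@H](C)CO[Si](C)(C)C(C)(C)C | intermediate
7 | (2E,4E,6S)-7-[(tert-butyldimethylsilyl)oxy]-2,4-diethyl-6-methylhepta-2,4-dienal | O=C/C(CC)=C/C(CC)=C/[C@H](C)CO[Si](C)(C)C(C)(C)C | intermediate
8 | diethyl benzylphosphonate | CCOP(=O)(Cc1ccccc1)OCC | starting material
9 | tert-butyl{[(2S,3E,5E,7E)-4,6-diethyl-2-methyl-8-phenylocta-3,5,7-trien-1-yl]oxy}dimethylsilane | c1ccccc1/C=C/C(CC)=C/C(CC)=C/[C@H](C)CO[Si](C)(C)C(C)(C)C | intermediate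
10 | (2S,3E,5E,7E)-4,6-diethyl-2-methyl-8-phenylocta-3,5,7-trien-1-ol | c1ccccc1/C=C/C(CC)=C/C(CC)=C/[C@H](C)CO | intermediate
11 | (2S,3E,5E,7E)-4,6-diethyl-2-methyl-8-phenylocta-3,5,7-trienal | c1ccccc1/C=C/C(CC)=C/C(CC)=C/[C@H](C)C=O | intermediate
12 | (E)-2-ethylbut-2-enoic acid | C/C=C(/C(=O)O)CC | starting material
13 | methanol | CO | starting material
14 | methyl (E)-2-ethylbut-2-enoate | C/C=C(/C(=O)OC)CC | intermediate
15 | tert-butyl[(2-ethyl-1-methoxybuta-1,3-dien-1-yl)oxy]dimethylsilane (E/Z mixture at the ketene acetal) | C=CC(CC)=C(OC)O[Si](C)(C)C(C)(C)C | intermediate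
16 | methyl (2E,5S,6S,7E,9E,11E)-2,8,10-triethyl-5-hydroxy-6-methyl-12-phenyldodeca-2,7,9,11-tetraenoate | c1ccccc1/C=C/C(CC)=C/C(CC)=C/[C@H](C)[C@@H](O)C/C=C(\CC)C(=O)OC | intermediate
17 | (2E,5S,6S,7E,9E,11E)-2,8,10-triethyl-6-methyl-12-phenyldodeca-2,7,9,11-tetraene-1,5-diol | c1ccccc1/C=C/C(CC)=C/C(CC)=C/[C@H](C)[C@@H](O)C/C=C(\CC)CO | intermediate
18 | water | O | starting material
19 | (2E,5S,6S,7E,9E,11E)-2,8,10-triethyl-5-hydroxy-6-methyl-12-phenyldodeca-2,7,9,11-tetraenal (hydroxy enal) | c1ccccc1/C=C/C(CC)=C/C(CC)=C/[C@H](C)[C@@H](O)C/C=C(\CC)C=O | intermediate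
20 | (1S,2S,3aS,4R,5S,7aR)-4,5,7-triethyl-2-hydroxy-1-methyl-5-[(E)-2-phenylethenyl]-2,3,3a,4,5,7a-hexahydro-1H-indene-4-carbaldehyde (bicyclic hydroxy aldehyde) | CCC1=C[C@@](/C=C/c2ccccc2)(CC)[C@](CC)(C=O)[C@@H]2[C@@H]1[C@H](C)[C@@H](O)C2 | intermediate
21 | (1S,3aS,4R,5S,7aR)-4,5,7-triethyl-1-methyl-2-oxo-5-[(E)-2-phenylethenyl]-2,3,3a,4,5,7a-hexahydro-1H-indene-4-carbaldehyde (bicyclic keto aldehyde) | CCC1=C[C@@](/C=C/c2ccccc2)(CC)[C@](CC)(C=O)[C@@H]2[C@@H]1[C@H](C)C(=O)C2 | intermediate
22 | (1S,3aS,4R,5S,7aR)-4,5,7-triethyl-1-methyl-2-oxo-5-[(E)-2-phenylethenyl]-2,3,3a,4,5,7a-hexahydro-1H-indene-4-carboxylic acid | CCC1=C[C@@](/C=C/c2ccccc2)(CC)[C@](CC)(C(=O)O)[C@@H]2[C@@H]1[C@H](C)C(=O)C2 | intermediate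
23 | iodoethane | CCI | starting material
24 | (1S,3S,3aR,4R,5S,7aR)-3,4,5,7-tetraethyl-1-methyl-2-oxo-5-[(E)-2-phenylethenyl]-2,3,3a,4,5,7a-hexahydro-1H-indene-4-carboxylic acid | CCC1=C[C@@](/C=C/c2ccccc2)(CC)[C@](CC)(C(=O)O)[C@@H]2[C@@H]1[C@H](C)C(=O)[C@H]2CC | target

## Step count and risks

Total step count: 13. Longest linear sequence: 11 (steps 1–7 and 10–13); steps 8–9 are the side branch to 15.

The three steps most likely to fail:

Step 12 (the new anodic relay). Risks are:
- oxidation of the secondary carbinol before cyclisation;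
- attack of the oxoammonium on the electron-rich triene;
- a slow cycloaddition, because it builds two adjacent quaternary carbons;
- an endo:exo ratio that now rests on the formyl group alone;
- sluggish oxidation of the neopentyl aldehyde.

The fallback uses known chemistry only, sets out from 16 and comes back at 22. Ester 16 is heated in toluene with BHT at 110 °C so that the enoate itself serves as dienophile in a thermal IMDA, giving methyl (1S,2S,3aS,4R,5S,7aR)-4,5,7-triethyl-2-hydroxy-1-methyl-5-[(E)-2-phenylethenyl]-2,3,3a,4,5,7a-hexahydro-1H-indene-4-carboxylate F1. Dess–Martin oxidation of the carbinol then gives the keto ester methyl (1S,3aS,4R,5S,7aR)-4,5,7-triethyl-1-methyl-2-oxo-5-[(E)-2-phenylethenyl]-2,3,3a,4,5,7a-hexahydro-1H-indene-4-carboxylate F2. The hindered methyl ester is cleaved by SN2 demethylation with LiI in refluxing pyridine, which delivers 22 for step 13.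

Step 13 (ethylation of the dianion). Risks are deprotonation at C1 instead of C3, over-alkylation and the low reactivity of ethyl iodide. The fallback sets out from 22 and comes back at 24, replacing alkylation by aldol chemistry. The same dianion is quenched with acetaldehyde to give the 3-(1-hydroxyethyl) keto acid F3. Acid-catalysed dehydration (p-TsOH, benzene, 60 °C) gives the 3-ethylidene enone acid F4. Conjugate reduction with excess [(Ph3P)CuH]6 (the first hydride equivalent is consumed by the acid), followed by brief DBU equilibration, sets the C3 ethyl group trans to C4 and gives 24.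

Step 10 (vinylogous Mukaiyama aldol). Aldehyde 11 can epimerise or conjugate under the Lewis acid, the triene can be attacked by BF3, and some α-attack of the dienolate is possible. The fallback sets out from 11 and comes back at 16, building the same chain by a Lewis-acid-free aldol/Wittig sequence. Crude 11 is added at −78 °C to the lithium enolate of N-methoxy-N-methylacetamide, giving (3S,4S,5E,7E,9E)-6,8-diethyl-3-hydroxy-N-methoxy-N,4-dimethyl-10-phenyldeca-5,7,9-trienamide F5. i-Bu2AlH at −78 °C reduces the amide to (3S,4S,5E,7E,9E)-6,8-diethyl-3-hydroxy-4-methyl-10-phenyldeca-5,7,9-trienal F6. Wittig olefination with methyl 2-(triphenylphosphoranylidene)butanoate then gives the (E)-enoate 16.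

## Further compounds

F1 | step 12 | methyl (1S,2S,3aS,4R,5S,7aR)-4,5,7-triethyl-2-hydroxy-1-methyl-5-[(E)-2-phenylethenyl]-2,3,3a,4,5,7a-hexahydro-1H-indene-4-carboxylate | CCC1=C[C@@](/C=C/c2ccccc2)(CC)[C@](CC)(C(=O)OC)[C@@H]2[C@@H]1[C@H](C)[C@@H](O)C2
F2 | step 12 | methyl (1S,3aS,4R,5S,7aR)-4,5,7-triethyl-1-methyl-2-oxo-5-[(E)-2-phenylethenyl]-2,3,3a,4,5,7a-hexahydro-1H-indene-4-carboxylate | CCC1=C[C@@](/C=C/c2ccccc2)(CC)[C@](CC)(C(=O)OC)[C@@H]2[C@@H]1[C@H](C)C(=O)C2
F3 | step 13 | 3-(1-hydroxyethyl) derivative of keto acid 22 (mixture at C3 and the carbinol carbon) | CCC1=C[C@@](/C=C/c2ccccc2)(CC)[C@](CC)(C(=O)O)[C@@H]2[C@@H]1[C@H](C)C(=O)C2C(C)O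
F4 | step 13 | 3-ethylidene derivative of keto acid 22 (E/Z mixture) | CCC1=C[C@@](/C=C/c2ccccc2)(CC)[C@](CC)(C(=O)O)[C@@H]2[C@@H]1[C@H](C)C(=O)C2=CC
F5 | step 10 | (3S,4S,5E,7E,9E)-6,8-diethyl-3-hydroxy-N-methoxy-N,4-dimethyl-10-phenyldeca-5,7,9-trienamide | c1ccccc1/C=C/C(CC)=C/C(CC)=C/[C@H](C)[C@@H](O)CC(=O)N(C)OC
F6 | step 10 | (3S,4S,5E,7E,9E)-6,8-diethyl-3-hydroxy-4-methyl-10-phenyldeca-5,7,9-trienal | c1ccccc1/C=C/C(CC)=C/C(CC)=C/[C@H](C)[C@@H](O)CC=O
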